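Ring A is cut at C7–C8 and C5–C6, once the 4'-O-MOM group is set aside. This leaves a 5-aryl-4-pyranone ester (rings C and B) and a C6–C7 acyl unit, 5-methylhex-4-enoic acid, which is made through its methyl ester and used as the imidazolide.
Enabling feature: ring A is fused to ring C along the C4a–C8a bond. C8 can therefore start as the lateral CH2 on pyranone C2 (= C8a) and C5 as the ester carbon on pyranone C3 (= C4a), and the 6- and 8-prenyl groups enter as plain sp3 chains.
Ring C is cut at O1–C2 and C2–C3 (one carbon from an amide acetal) and at C4–C4a (C-acylation of a prenylated acetoacetate by the ring B arylacetyl chloride).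
Forward order: ring B is bought and dressed (MOM ether, directed metalation and prenylation at C3', one-carbon homologation of the aldehyde). Ring C closes in step 7, ring A in step 11, and the MOM group falls in step 12.
Stereochemistry: the target has no stereocentre and no alkene with E/Z isomers, so nothing has to be set.

Key step: step 11

Remark: deprotonated or metalated forms of a numbered compound (enolates, aryllithiums, phenoxides) count as reactive states of that compound, while every in-flask intermediate with a new covalent skeleton carries its own number.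

Step 1
Reactants: 1 4-hydroxy-2-methoxybenzaldehyde
Product: 2 2-methoxy-4-(methoxymethoxy)benzaldehyde
Conditions: MOMCl, iPr2NEt, CH2Cl2, 0 °C to rt
Reagents that add atoms: chloromethyl methyl ether (MOMCl), COCCl
Why: Williamson-type O-alkylation: the amine base deprotonates the only acidic group, the para-formyl phenol, and the very reactive chloromethyl ether alkylates the phenoxide without touching the aldehyde or the aryl methyl ether.

Step 2
Reactants: 2 2-methoxy-4-(methoxymethoxy)benzaldehyde; 3 prenyl bromide (1-bromo-3-methylbut-2-ene)
Product: 6 2-methoxy-4-(methoxymethoxy)-3-(3-methylbut-2-enyl)benzaldehyde, via lithium amino alkoxide 4 (not isolated), via prenylated lithium amino alkoxide 5 (not isolated)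
Conditions: 1-methylpiperazine, n-BuLi, THF, -20 °C; 2; n-BuLi, -20 to 0 °C; 3, -78 °C to rt; H2O
Reagents that add atoms: none
Why: Directed ortho-metalation with in situ alpha-amino alkoxide masking of the aldehyde: lithium 4-methylpiperazin-1-ide adds to the formyl group to give 4, whose weakly directing alkoxide leaves the metalation to the cooperating OMe and OMOM groups so that the C3–H between them is lithiated, SN2 alkylation by the allylic bromide gives 5, and water releases the aldehyde.

Step 3
Reactants: 6 2-methoxy-4-(methoxymethoxy)-3-(3-methylbut-2-enyl)benzaldehyde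
Product: 8 2-[2-methoxy-4-(methoxymethoxy)-3-(3-methylbut-2-enyl)phenyl]acetonitrile, via N-(1-tosylalkenyl)formamide 7 (not isolated)
Conditions: TosMIC, t-BuOK, DME, -50 °C; then MeOH, reflux
Reagents that add atoms: p-toluenesulfonylmethyl isocyanide (TosMIC), Cc1ccc(cc1)S(=O)(=O)C[N+]#[C-]
Why: van Leusen reductive cyanation of an aldehyde: the TosMIC anion adds to the formyl group, the oxazoline formed opens to formamide 7, and methanolysis of the formyl group with loss of sulfinate gives the nitrile one carbon longer under purely basic conditions that spare the MOM ether and the alkene.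

Step 4
Reactants: 8 2-[2-methoxy-4-(methoxymethoxy)-3-(3-methylbut-2-enyl)phenyl]acetonitrile
Product: 9 2-[2-methoxy-4-(methoxymethoxy)-3-(3-methylbut-2-enyl)phenyl]acetic acid
Conditions: KOH, EtOH–H2O, reflux; 1 M HCl to pH 4, 0 °C
Reagents that add atoms: water, O; potassium hydroxide, [K+].[OH-]
Why: Alkaline nitrile hydrolysis: hydroxide converts the unhindered arylacetonitrile through the amide into the carboxylate, base leaves the MOM acetal, the methyl ether and the prenyl group untouched, and the cold acidification stops at pH 4 to protect the acetal.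

Step 5
Reactants: 10 methyl acetoacetate; 3 prenyl bromide
Product: 11 methyl 7-methyl-3-oxooct-6-enoate
Conditions: NaH, THF, 0 °C; n-BuLi, 0 °C; 3, 0 °C to rt; 1 M HCl
Reagents that add atoms: none
Why: Gamma-alkylation of the acetoacetate dianion: the terminal carbanion, generated last and the more basic of the two sites, displaces the allylic bromide by SN2 while the inner enolate stays unreactive, so only the C4 carbon is prenylated.

Step 6
Reactants: 9 2-[2-methoxy-4-(methoxymethoxy)-3-(3-methylbut-2-enyl)phenyl]acetic acid; 11 methyl 7-methyl-3-oxooct-6-enoate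
Product: 13 methyl 2-{2-[2-methoxy-4-(methoxymethoxy)-3-(3-methylbut-2-enyl)phenyl]acetyl}-7-methyl-3-oxooct-6-enoate, via arylacetyl chloride 12 (not isolated)
Conditions: 9, Me2C=C(Cl)NMe2, CH2Cl2, 0 °C; then 11, MgCl2, pyridine, CH2Cl2, 0 °C to rt
Reagents that add atoms: none
Why: C-acylation of a magnesium beta-keto ester chelate under MgCl2–pyridine soft enolisation: the alpha-chloroenamine makes acid chloride 12 without releasing HCl, which protects the MOM ether and the alkenes, and the magnesium chelate ties up both enolate oxygens so that the acyl group goes to carbon.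

Step 7
Reactants: 13 methyl 2-{2-[2-methoxy-4-(methoxymethoxy)-3-(3-methylbut-2-enyl)phenyl]acetyl}-7-methyl-3-oxooct-6-enoate
Product: 15 methyl 5-[2-methoxy-4-(methoxymethoxy)-3-(3-methylbut-2-enyl)phenyl]-2-(4-methylpent-3-enyl)-4-oxopyran-3-carboxylate, via enaminone 14 (not isolated)
Conditions: Me2NCH(OMe)2, toluene, 80 °C, N2 sweep; then AcOH (cat.), 80 °C
Reagents that add atoms: N,N-dimethylformamide dimethyl acetal, COC(OC)N(C)C
Why: Amide acetal condensation followed by addition–elimination ring closure, the reaction type that turns deoxybenzoins into isoflavones and 3-acyl-4-hydroxypyranones into fused 4-pyranones: the benzylic CH2 is the most acidic free methylene and gives enaminone 14, the enol oxygen of the alkyl ketone then displaces dimethylamine, and sweeping out methanol and dimethylamine limits retro-Claisen cleavage of the tricarbonyl.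

Step 8
Reactants: 16 2-methylbut-3-en-2-ol
Product: 18 methyl 5-methylhex-4-enoate, via mixed ketene acetal 17 (not isolated)
Conditions: MeC(OMe)3, EtCO2H (cat.), 110–130 °C, MeOH distilled off
Reagents that add atoms: trimethyl orthoacetate, COC(C)(OC)OC
Why: Johnson–Claisen rearrangement: acid-catalysed exchange and loss of methanol give ketene acetal 17, whose [3,3] shift moves the oxygen-bound tertiary allyl unit to carbon and delivers the gamma,delta-unsaturated ester with the trisubstituted alkene.

Step 9
Reactants: 18 methyl 5-methylhex-4-enoate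
Product: 19 5-methylhex-4-enoic acid
Conditions: LiOH, THF–H2O, rt; 1 M HCl, 0 °C
Reagents that add atoms: lithium hydroxide, [Li+].[OH-]
Why: Saponification of an unhindered methyl ester; the isolated alkene is inert to hydroxide and the brief cold acidification is too mild for lactonisation onto it.

Step 10
Reactants: 19 5-methylhex-4-enoic acid
Product: 20 1-(imidazol-1-yl)-5-methylhex-4-en-1-one
Conditions: CDI, CH2Cl2, rt; cold H2O wash
Reagents that add atoms: 1,1'-carbonyldiimidazole (CDI), O=C(n1ccnc1)n1ccnc1
Why: Carboxyl activation with carbonyldiimidazole: the mixed anhydride loses CO2 and gives the acyl imidazole under neutral conditions, and the water wash removes the free imidazole that would otherwise quench the carbanion of the next step.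

Step 11
Reactants: 15 methyl 5-[2-methoxy-4-(methoxymethoxy)-3-(3-methylbut-2-enyl)phenyl]-2-(4-methylpent-3-enyl)-4-oxopyran-3-carboxylate; 20 1-(imidazol-1-yl)-5-methylhex-4-en-1-one
Product: 22 5,7-dihydroxy-3-[2-methoxy-4-(methoxymethoxy)-3-(3-methylbut-2-enyl)phenyl]-6,8-bis(3-methylbut-2-enyl)chromen-4-one, via lateral ketone 21 (not isolated)
Conditions: LiN(iPr)2 (1.05 equiv), THF, -78 °C; 20 (1.05 equiv), -78 to -30 °C; LiN(iPr)2 (2.5 equiv), -78 to 0 °C; AcOH
Reagents that add atoms: none
Why: Proposed new method: lithium diisopropylamide removes a proton from the lateral CH2 on pyranone C2, which is vinylogous to both the C4 ketone and the C3 ester, and the chelated lithium dienolate is acylated at that carbon by imidazolide 20 to give ketone 21 (C7–C8 bond), the expelled imidazolide being basic enough to absorb the acidic C8–H; the acid is activated because so stabilised a carbanion would attack a plain alkyl ester too slowly. The second charge of base deprotonates imidazole and the outer alpha carbon of 21 (future C6), and this terminal carbon of the dianion adds to the adjacent C3 ester in a 6-exo-trig Dieckmann-type closure (C5–C6 bond), after which loss of methoxide and two enolisations deliver aromatic ring A as its 5,7-diphenoxide. The closest known reaction types are the Staunton–Weinreb annulation, the acylation–Claisen cyclisation of o-toluate carbanions to naphthalene-1,3-diols, the lateral metalation of 2-alkyl-4-pyranones and the C-acylation of stabilised enolates by acyl imidazoles; their combination on a pyranone ester to build a benzene ring is what has not been shown. No stereocentre survives, since the one at C8 of 21 is erased on aromatisation. The step needs C- rather than O-acylation, which the lithium chelate between the C4 oxygen and the ester carbonyl and the lithium-binding imidazolide donor should secure, and C- rather than O-closure, which is secured thermodynamically because closure through the C7 enolate oxygen to a fused 2-pyranone is reopened by the liberated methoxide whereas closure through C6 ends in an aromatic diphenoxide. The inner alpha carbon C8 could reach the ester only through a four-membered ring, so C6 is the only carbon that can close.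

Step 12
Reactants: 22 5,7-dihydroxy-3-[2-methoxy-4-(methoxymethoxy)-3-(3-methylbut-2-enyl)phenyl]-6,8-bis(3-methylbut-2-enyl)chromen-4-one
Product: 23 5,7-dihydroxy-3-[4-hydroxy-2-methoxy-3-(3-methylbut-2-enyl)phenyl]-6,8-bis(3-methylbut-2-enyl)chromen-4-one (CNP0331360.0)
Conditions: 3 M aq HCl (cat.), MeOH, 40 °C
Reagents that add atoms: none
Why: Acid-catalysed acetal exchange (MOM cleavage) as routinely applied to prenylated flavonoids: the aryl MOM acetal is protonated and methanolysed far faster than the trisubstituted alkenes are protonated at this acidity and temperature, so chroman formation with the neighbouring phenols should not compete.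

Compound list
1 | 4-hydroxy-2-methoxybenzaldehyde | COc1cc(O)ccc1C=O | starting material
2 | 2-methoxy-4-(methoxymethoxy)benzaldehyde | COCOc1ccc(C=O)c(OC)c1 | intermediate
3 | prenyl bromide (1-bromo-3-methylbut-2-ene) | CC(C)=CCBr | starting material
4 | lithium [2-methoxy-4-(methoxymethoxy)phenyl](4-methylpiperazin-1-yl)methanolate (racemic, formed in the flask) | [Li+].[O-]C(N1CCN(C)CC1)c1ccc(OCOC)cc1OC | intermediate
5 | lithium [2-methoxy-4-(methoxymethoxy)-3-(3-methylbut-2-enyl)phenyl](4-methylpiperazin-1-yl)methanolate (racemic, formed in the flask) | [Li+].[O-]C(N1CCN(C)CC1)c1ccc(OCOC)c(CC=C(C)C)c1OC | intermediate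
6 | 2-methoxy-4-(methoxymethoxy)-3-(3-methylbut-2-enyl)benzaldehyde | COCOc1ccc(C=O)c(OC)c1CC=C(C)C | intermediate
7 | N-{2-[2-methoxy-4-(methoxymethoxy)-3-(3-methylbut-2-enyl)phenyl]-1-(4-methylphenyl)sulfonylethenyl}formamide (formed in the flask) | O=CNC(=Cc1ccc(OCOC)c(CC=C(C)C)c1OC)S(=O)(=O)c1ccc(C)cc1 | intermediate
8 | 2-[2-methoxy-4-(methoxymethoxy)-3-(3-methylbut-2-enyl)phenyl]acetonitrile | COCOc1ccc(CC#N)c(OC)c1CC=C(C)C | intermediate
9 | 2-[2-methoxy-4-(methoxymethoxy)-3-(3-methylbut-2-enyl)phenyl]acetic acid | COCOc1ccc(CC(=O)O)c(OC)c1CC=C(C)C | intermediate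
10 | methyl acetoacetate | COC(=O)CC(C)=O | starting material
11 | methyl 7-methyl-3-oxooct-6-enoate | COC(=O)CC(=O)CCC=C(C)C | intermediate
12 | 2-[2-methoxy-4-(methoxymethoxy)-3-(3-methylbut-2-enyl)phenyl]acetyl chloride (formed in the flask) | COCOc1ccc(CC(=O)Cl)c(OC)c1CC=C(C)C | intermediate
13 | methyl 2-{2-[2-methoxy-4-(methoxymethoxy)-3-(3-methylbut-2-enyl)phenyl]acetyl}-7-methyl-3-oxooct-6-enoate (drawn as the triketo form, largely enolised) | COC(=O)C(C(=O)CCC=C(C)C)C(=O)Cc1ccc(OCOC)c(CC=C(C)C)c1OC | intermediate
14 | methyl 2-{3-(dimethylamino)-2-[2-methoxy-4-(methoxymethoxy)-3-(3-methylbut-2-enyl)phenyl]prop-2-enoyl}-7-methyl-3-oxooct-6-enoate (formed in the flask) | COC(=O)C(C(=O)CCC=C(C)C)C(=O)C(=CN(C)C)c1ccc(OCOC)c(CC=C(C)C)c1OC | intermediate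
15 | methyl 5-[2-methoxy-4-(methoxymethoxy)-3-(3-methylbut-2-enyl)phenyl]-2-(4-methylpent-3-enyl)-4-oxopyran-3-carboxylate | COC(=O)c1c(CCC=C(C)C)occ(-c2ccc(OCOC)c(CC=C(C)C)c2OC)c1=O | intermediate
16 | 2-methylbut-3-en-2-ol | C=CC(C)(C)O | starting material
17 | 1-methoxy-1-(2-methylbut-3-en-2-yloxy)ethene (formed in the flask) | C=C(OC)OC(C)(C)C=C | intermediate
18 | methyl 5-methylhex-4-enoate | COC(=O)CCC=C(C)C | intermediate
19 | 5-methylhex-4-enoic acid | CC(C)=CCCC(=O)O | intermediate
20 | 1-(imidazol-1-yl)-5-methylhex-4-en-1-one | CC(C)=CCCC(=O)n1ccnc1 | intermediate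
21 | methyl 2-(2,10-dimethyl-6-oxoundeca-2,9-dien-5-yl)-5-[2-methoxy-4-(methoxymethoxy)-3-(3-methylbut-2-enyl)phenyl]-4-oxopyran-3-carboxylate (racemic, formed in the flask) | COC(=O)c1c(C(CC=C(C)C)C(=O)CCC=C(C)C)occ(-c2ccc(OCOC)c(CC=C(C)C)c2OC)c1=O | intermediate
22 | 5,7-dihydroxy-3-[2-methoxy-4-(methoxymethoxy)-3-(3-methylbut-2-enyl)phenyl]-6,8-bis(3-methylbut-2-enyl)chromen-4-one | COCOc1ccc(-c2coc3c(CC=C(C)C)c(O)c(CC=C(C)C)c(O)c3c2=O)c(OC)c1CC=C(C)C | intermediate
23 | 5,7-dihydroxy-3-[4-hydroxy-2-methoxy-3-(3-methylbut-2-enyl)phenyl]-6,8-bis(3-methylbut-2-enyl)chromen-4-one (CNP0331360.0) | COc1c(-c2coc3c(CC=C(C)C)c(O)c(CC=C(C)C)c(O)c3c2=O)ccc(O)c1CC=C(C)C | target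

Total step count: 12.
Longest linear sequence: 8 steps (1, 2, 3, 4, 6, 7, 11, 12), counted from 4-hydroxy-2-methoxybenzaldehyde.

Steps most likely to fail

Risk 1, step 11.
- The dienolate may be acylated on oxygen, or it may exchange protons with the acylated product faster than it is acylated.
- The ketone enolate may close through oxygen.
- Amide or methoxide may open the pyranone at its unsubstituted CH.
- The fallback splits the annulation into known operations at a lower oxidation level and sets out from 15 and 18.
- i-Bu2AlH (toluene, -78 °C) should reduce 18 to 5-methylhex-4-enal F1.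
- The lateral lithium carbanion of 15 (LiN(iPr)2, THF, -78 °C) should add to this aldehyde in the aldol-type addition that is well known for 2-alkyl-4-pyranones. A quench at -78 °C, before the alkoxide can lactonise onto the ester, should give methyl 2-(6-hydroxy-2,10-dimethylundeca-2,9-dien-5-yl)-5-[2-methoxy-4-(methoxymethoxy)-3-(3-methylbut-2-enyl)phenyl]-4-oxopyran-3-carboxylate F2 as a diastereomer mixture of no consequence.
- Dess–Martin periodinane (CH2Cl2, rt) should then give ketone 21, now as an isolated compound.
- NaH in THF (0 °C to rt) should close 21 to 22, where the route is rejoined. This is the intramolecular Claisen condensation that converts 2-(2-oxoalkyl)benzoates into naphthalene-1,3-diols.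

Risk 2, step 7.
- The acetal may condense at the alkyl instead of the benzylic methylene, or it may methylate the acidic enol.
- The liberated dimethylamine and methanol may cleave the tricarbonyl by retro-Claisen deacylation.
- The fallback replaces the amide acetal by strong-base dianion chemistry and sets out from 13.
- LiN(iPr)2 (2.2 equiv, THF, -78 °C) should deprotonate first the central CH and then the benzylic CH2. The terminal benzylic carbanion should be formylated by methyl formate, in the classical terminal acylation of beta-dicarbonyl dianions, to give methyl 2-{3-hydroxy-2-[2-methoxy-4-(methoxymethoxy)-3-(3-methylbut-2-enyl)phenyl]prop-2-enoyl}-7-methyl-3-oxooct-6-enoate F3.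
- Mild cyclodehydration with pyridinium p-toluenesulfonate in toluene at 60 °C should then close the 4-pyranone and rejoin the route at 15.

Risk 3, step 2.
- Metalation may occur at C5 or C6 instead of C3.
- The masked aldehyde may collapse early and suffer butyl addition.
- The fallback avoids aryllithium chemistry altogether and sets out from 3 together with commercial 2,4-dihydroxybenzaldehyde.
- In aqueous KOH (0 °C to rt) the resorcinolate should be C-alkylated between its two oxygens to give 2,4-dihydroxy-3-(3-methylbut-2-enyl)benzaldehyde F4, which is separated from its regioisomers at this cheap first stage.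
- MOMCl with K2CO3 in acetone should protect only the 4-OH, because the 2-OH is hydrogen-bonded to the aldehyde. This gives 2-hydroxy-4-(methoxymethoxy)-3-(3-methylbut-2-enyl)benzaldehyde F5.
- MeI with K2CO3 in DMF should methylate the remaining phenol and rejoin the route at 6.

Further compounds
F1 | step 11 | 5-methylhex-4-enal | CC(C)=CCCC=O
F2 | step 11 | methyl 2-(6-hydroxy-2,10-dimethylundeca-2,9-dien-5-yl)-5-[2-methoxy-4-(methoxymethoxy)-3-(3-methylbut-2-enyl)phenyl]-4-oxopyran-3-carboxylate (diastereomer mixture) | COC(=O)c1c(C(CC=C(C)C)C(O)CCC=C(C)C)occ(-c2ccc(OCOC)c(CC=C(C)C)c2OC)c1=O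
F3 | step 7 | methyl 2-{3-hydroxy-2-[2-methoxy-4-(methoxymethoxy)-3-(3-methylbut-2-enyl)phenyl]prop-2-enoyl}-7-methyl-3-oxooct-6-enoate | COC(=O)C(C(=O)CCC=C(C)C)C(=O)C(=CO)c1ccc(OCOC)c(CC=C(C)C)c1OC
F4 | step 2 | 2,4-dihydroxy-3-(3-methylbut-2-enyl)benzaldehyde | CC(C)=CCc1c(O)ccc(C=O)c1O
F5 | step 2 | 2-hydroxy-4-(methoxymethoxy)-3-(3-methylbut-2-enyl)benzaldehyde | COCOc1ccc(C=O)c(O)c1CC=C(C)C
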